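**Plan**

Target numbering: O1, C2 (heptyl), C3, C4 (ketone), C4a, C5, C6 (decyl), O7, C8 (lactone C=O), C8a; ring A is the lactone, ring B the dihydropyranone.
Retrosynthetic cuts, in order: C4–C4a of ring B; the ring-A alkene C4a=C8a (metathesis); the lactone ester bond C8–O7; the enol ether at C8a into a secondary alcohol, a diazophosphonoacetate and formaldehyde.
Forward: fragment 1, (R)-dec-1-en-3-ol, is turned into a 2-alkoxyacrylic acid (O–H insertion, methylenation, saponification) and esterified with fragment 2, (R)-tetradec-1-en-4-ol; metathesis closes ring A; the vinyl group becomes CH2–CHO; ring B is closed last.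
Enabling feature: C4a=C8a of ring A is a captodative α-alkoxy enoate whose β-carbon C4a is in 6-endo reach of an acyl radical at C4 (tether C3–C2–O1 on C8a). The radical then formed at C8a is flanked by O1 and the C8 carbonyl and has a single β-hydrogen (on C4a), so cobalt-mediated loss of that hydrogen restores C4a=C8a and gives the vinylogous ester directly.
Stereochemistry: C2 comes from Sharpless kinetic resolution of racemic dec-1-en-3-ol, C6 from (R)-1,2-epoxydodecane; no later step touches either center and the key step creates none.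

Key step: step 11

Assumption: (R)-1,2-epoxydodecane (8) is bought as the single enantiomer; a racemic batch would first be resolved by hydrolytic kinetic resolution.

**Route**

Step 1
Reactants: 1 (±)-dec-1-en-3-ol
Product: 2 (3R)-dec-1-en-3-ol
Conditions: Ti(OiPr)4 (10 mol %), L-(+)-diisopropyl tartrate (15 mol %), tBuOOH (0.6 equiv), 4 Å MS, CH2Cl2, −20 °C, run past half conversion
Reagents that add atoms: none
Why: Sharpless kinetic resolution: the titanium–L-(+)-tartrate catalyst should epoxidize the (S)-enantiomer much faster (to the erythro epoxy alcohol), so the slow-reacting (R)-alcohol is recovered enantioenriched; this sets C2 of the target.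

Step 2
Reactants: 3 triethyl phosphonoacetate
Product: 4 ethyl 2-diazo-2-(diethoxyphosphoryl)acetate
Conditions: 4-acetamidobenzenesulfonyl azide (1.1 equiv), DBU (1.2 equiv), MeCN, 0 °C to rt
Reagents that add atoms: 4-acetamidobenzenesulfonyl azide, CC(=O)Nc1ccc(cc1)S(=O)(=O)N=[N+]=[N-]
Why: Regitz diazo transfer to the doubly activated methylene of the phosphonoacetate.

Step 3
Reactants: 2 (3R)-dec-1-en-3-ol; 4 ethyl 2-diazo-2-(diethoxyphosphoryl)acetate
Product: 5 ethyl 2-{[(3R)-dec-1-en-3-yl]oxy}-2-(diethoxyphosphoryl)acetate (both epimers at the phosphonate carbon)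
Conditions: Rh2(OAc)4 (1 mol %), benzene, 80 °C, slow addition of 4
Reagents that add atoms: none
Why: Rhodium-carbenoid O–H insertion into a secondary allylic alcohol should outrun cyclopropanation; the C–O bond of 2 is not touched, so its configuration is kept, and the new phosphonate-bearing center is an inconsequential epimer mixture.

Step 4
Reactants: 5 ethyl 2-{[(3R)-dec-1-en-3-yl]oxy}-2-(diethoxyphosphoryl)acetate
Product: 6 ethyl 2-{[(3R)-dec-1-en-3-yl]oxy}prop-2-enoate
Conditions: LiN(SiMe3)2, THF, −78 °C; then paraformaldehyde, −78 °C to rt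
Reagents that add atoms: formaldehyde (as paraformaldehyde), C=O
Why: Horner–Wadsworth–Emmons methylenation converts both epimers of 5 into the same 2-alkoxyacrylate, the standard entry to enol-pyruvate-type ethers.

Step 5
Reactants: 6 ethyl 2-{[(3R)-dec-1-en-3-yl]oxy}prop-2-enoate
Product: 7 2-{[(3R)-dec-1-en-3-yl]oxy}prop-2-enoic acid
Conditions: LiOH·H2O (2 equiv), THF/H2O, 0 °C to rt; then aq. HCl to pH 3 at 0 °C
Reagents that add atoms: lithium hydroxide, [Li+].[OH-]
Why: Saponification of the unhindered ethyl ester; the 2-alkoxyacrylate is a poor Michael acceptor and the allylic ether center is not acidic, so nothing else should change.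

Step 6
Reactants: 8 (2R)-2-decyloxirane [(R)-1,2-epoxydodecane]
Product: 9 (4R)-tetradec-1-en-4-ol
Conditions: CH2=CHMgBr (1.5 equiv), CuI (10 mol %), THF, −30 to 0 °C; quench with H2O
Reagents that add atoms: vinylmagnesium bromide, C=C[Mg]Br
Why: Copper-catalyzed SN2 opening of the terminal epoxide at its CH2 end by the vinyl Grignard reagent; the C–O bond at the stereocenter is not broken, so the (R) center (later C6) is retained.

Step 7
Reactants: 7 2-{[(3R)-dec-1-en-3-yl]oxy}prop-2-enoic acid; 9 (4R)-tetradec-1-en-4-ol
Product: 10 (4R)-tetradec-1-en-4-yl 2-{[(3R)-dec-1-en-3-yl]oxy}prop-2-enoate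
Conditions: DCC (1.2 equiv), DMAP (0.2 equiv), CH2Cl2, 0 °C to rt
Reagents that add atoms: none
Why: Steglich esterification of a secondary alcohol with the acrylic acid; no bond to either stereocenter is made or broken.

Step 8
Reactants: 10 (4R)-tetradec-1-en-4-yl 2-{[(3R)-dec-1-en-3-yl]oxy}prop-2-enoate
Product: 11 (6R)-6-decyl-3-{[(3R)-dec-1-en-3-yl]oxy}-5,6-dihydro-2H-pyran-2-one
Conditions: second-generation Grubbs catalyst (H2IMes)(PCy3)Cl2Ru=CHPh (5 mol %), CH2Cl2 (0.002 M), 40 °C
Reagents that add atoms: none
Why: Ring-closing metathesis from the homoallylic terminus onto the 1,1-disubstituted acrylate should give the six-membered unsaturated lactone (ring A), as with methacrylate esters of homoallylic alcohols; the allylic-ether vinyl group could only close a four- or nine-membered ring and should stay intact.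

Step 9
Reactants: 11 (6R)-6-decyl-3-{[(3R)-dec-1-en-3-yl]oxy}-5,6-dihydro-2H-pyran-2-one
Product: 13 (6R)-6-decyl-3-{[(3R)-1-hydroxydecan-3-yl]oxy}-5,6-dihydro-2H-pyran-2-one, via terminal 9-BBN adduct 12 (not isolated)
Conditions: 9-BBN (1.3 equiv), THF, 0 °C to rt; then aq. NaOAc, 30% H2O2, 0 °C to rt
Reagents that add atoms: 9-borabicyclo[3.3.1]nonane, B1C2CCCC1CCC2 (atoms kept only in 12); hydrogen peroxide, OO
Why: Anti-Markovnikov hydroboration with the bulky, chemoselective 9-BBN at the only monosubstituted alkene, then buffered peroxide oxidation of the C–B bond; the trisubstituted push–pull ring alkene and the lactone should not react.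

Step 10
Reactants: 13 (6R)-6-decyl-3-{[(3R)-1-hydroxydecan-3-yl]oxy}-5,6-dihydro-2H-pyran-2-one
Product: 14 (3R)-3-{[(6R)-6-decyl-2-oxo-5,6-dihydro-2H-pyran-3-yl]oxy}decanal
Conditions: Dess–Martin periodinane (1.3 equiv), pyridine (3 equiv), CH2Cl2, 0 °C to rt; used without storage
Reagents that add atoms: none
Why: Dess–Martin oxidation under buffered, non-basic conditions stops at the aldehyde and should avoid β-elimination of the enol-ether oxygen.

Step 11
Reactants: 14 (3R)-3-{[(6R)-6-decyl-2-oxo-5,6-dihydro-2H-pyran-3-yl]oxy}decanal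
Product: 17 (2R,6R)-6-decyl-2-heptyl-2,3,5,6-tetrahydropyrano[3,4-b]pyran-4,8-dione, via acyl radical 15 (not isolated), via ring-closed C8a radical 16 (not isolated)
Conditions: (nBu4N)4[W10O32] (2 mol %), Co(dmgH)2(py)Cl (5 mol %), MeCN (0.005 M), 390 nm LEDs, Ar, 25 °C
Reagents that add atoms: none
Why: Proposed new method: photoexcited decatungstate abstracts the weak, hydridic formyl hydrogen of 14 to give the nucleophilic σ-acyl radical 15, which adds to C4 of the lactone (the β-carbon of the captodative α-alkoxy enoate, C4a of 17) and leaves the tertiary radical 16 at C8a, stabilized by O1 and the C8 carbonyl; the divalent cobalt complex Co(dmgH)2(py), formed from the precatalyst by the reduced polyoxotungstate, then removes the only β-hydrogen of 16 (C4a–H, also α to the new ketone) by hydrogen-atom abstraction or by Co–C bond formation and β-hydride elimination, and the cobalt hydride releases H2 with the proton stored on the reduced polyoxotungstate, so both catalysts turn over and the net change is 14 → 17 + H2. The closest known reaction types are the decatungstate-photocatalyzed hydroacylation of electron-poor alkenes with aldehydes, tin-hydride 6-endo acyl radical cyclizations onto enoates, and cobaloxime-terminated dehydrogenative (Heck-type) radical alkenylations; the proposal merges them in an intramolecular, acceptorless form. Ring B closes in the 6-endo-trig mode: the 5-exo alternative would attack the fully substituted, oxygen-bearing C3 of the lactone (the future C8a) and give an unstabilized secondary radical, whereas attack at C4 of the lactone is polarity-matched and gives the captodative radical. No stereocenter is formed, because C4a and C8a both end sp2, and C2 and C6 are not involved (C2 is β to the acyl radical and should stay configurationally fixed under these neutral conditions). The step needs chemoselective hydrogen abstraction at the formyl C–H (secured by its low bond strength and hydridic character compared with the ether α-C–H and chain C–H bonds) and cyclization faster than decarbonylation (secured by the activated acceptor and by the primary nature of the alkyl radical that decarbonylation would give). It also needs site-selective desaturation, which the substrate secures because 16 carries a single β-C–H, so neither the isomeric enone toward C3 of 17 nor over-oxidation to the 4-pyranone, both risks of a separate ketone dehydrogenation, can arise from this intermediate.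

**Compound list**

1 | (±)-dec-1-en-3-ol | CCCCCCCC(O)C=C | starting material
2 | (3R)-dec-1-en-3-ol | CCCCCCC[C@@H](O)C=C | intermediate
3 | triethyl phosphonoacetate | CCOC(=O)CP(=O)(OCC)OCC | starting material
4 | ethyl 2-diazo-2-(diethoxyphosphoryl)acetate | CCOC(=O)C(=[N+]=[N-])P(=O)(OCC)OCC | intermediate
5 | ethyl 2-{[(3R)-dec-1-en-3-yl]oxy}-2-(diethoxyphosphoryl)acetate (epimer mixture at the phosphonate carbon) | CCCCCCC[C@H](C=C)OC(C(=O)OCC)P(=O)(OCC)OCC | intermediate
6 | ethyl 2-{[(3R)-dec-1-en-3-yl]oxy}prop-2-enoate | CCCCCCC[C@H](C=C)OC(=C)C(=O)OCC | intermediate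
7 | 2-{[(3R)-dec-1-en-3-yl]oxy}prop-2-enoic acid | CCCCCCC[C@H](C=C)OC(=C)C(=O)O | intermediate
8 | (2R)-2-decyloxirane [(R)-1,2-epoxydodecane] | CCCCCCCCCC[C@@H]1CO1 | starting material
9 | (4R)-tetradec-1-en-4-ol | CCCCCCCCCC[C@@H](O)CC=C | intermediate
10 | (4R)-tetradec-1-en-4-yl 2-{[(3R)-dec-1-en-3-yl]oxy}prop-2-enoate | CCCCCCC[C@H](C=C)OC(=C)C(=O)O[C@H](CCCCCCCCCC)CC=C | intermediate
11 | (6R)-6-decyl-3-{[(3R)-dec-1-en-3-yl]oxy}-5,6-dihydro-2H-pyran-2-one | CCCCCCC[C@H](C=C)OC1=CC[C@@H](CCCCCCCCCC)OC1=O | intermediate
12 | terminal 9-BBN adduct of 11 (boron on the former vinyl CH2; both centers spatially unchanged, not isolated) | CCCCCCC[C@H](CCB1C2CCCC1CCC2)OC3=CC[C@@H](CCCCCCCCCC)OC3=O | intermediate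
13 | (6R)-6-decyl-3-{[(3R)-1-hydroxydecan-3-yl]oxy}-5,6-dihydro-2H-pyran-2-one | CCCCCCC[C@H](CCO)OC1=CC[C@@H](CCCCCCCCCC)OC1=O | intermediate
14 | (3R)-3-{[(6R)-6-decyl-2-oxo-5,6-dihydro-2H-pyran-3-yl]oxy}decanal | CCCCCCC[C@H](CC=O)OC1=CC[C@@H](CCCCCCCCCC)OC1=O | intermediate
15 | (3R)-3-{[(6R)-6-decyl-2-oxo-5,6-dihydro-2H-pyran-3-yl]oxy}decanoyl radical (not isolated) | CCCCCCC[C@H](C[C]=O)OC1=CC[C@@H](CCCCCCCCCC)OC1=O | intermediate
16 | (2R,6R)-6-decyl-2-heptyl-4,8-dioxohexahydropyrano[3,4-b]pyran-8a-yl radical (C4a unspecified, not isolated) | CCCCCCCCCC[C@@H]1CC2[C](O[C@H](CCCCCCC)CC2=O)C(=O)O1 | intermediate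
17 | (2R,6R)-6-decyl-2-heptyl-2,3,5,6-tetrahydropyrano[3,4-b]pyran-4,8-dione | CCCCCCCCCC[C@@H]1CC2=C(O[C@H](CCCCCCC)CC2=O)C(=O)O1 | target

**Count and risks**

Total step count: 11. Longest linear sequence: 9 steps (steps 1, 3, 4, 5, 7, 8, 9, 10, 11); steps 2 and 6 are side branches.

Steps most likely to fail:

1. Step 11 (bears the new-method label). What may go wrong: after ring closure the C8a radical may be quenched by hydrogen back-transfer from the reduced polyoxotungstate instead of being desaturated by cobalt (net hydroacylation), or hydrogen abstraction may not stay at the formyl C–H. The fallback uses known reaction types and separates ring closure from dehydrogenation; it sets out from 14 and comes back to the route at 17. Pinnick oxidation (NaClO2, NaH2PO4, 2-methylbut-2-ene, tBuOH/H2O) would give (3R)-3-{[(6R)-6-decyl-2-oxo-5,6-dihydro-2H-pyran-3-yl]oxy}decanoic acid F1. Treatment with (PhSe)2 and PBu3 in CH2Cl2 would give the Se-phenyl selenoester F2. Bu3SnH/AIBN (syringe pump, benzene, 80 °C) would effect the tin-hydride 6-endo acyl radical cyclization to the saturated bicyclic keto lactone (2R,6R)-6-decyl-2-heptylhexahydropyrano[3,4-b]pyran-4,8-dione F3, an epimer mixture at C4a and C8a that converges in the next operation. Radical photobromination (NBS, hν, PhCF3) at the captodative C8a–H would give the 8a-bromide F4, which is not isolated and should lose HBr toward the acidic C4a–H on addition of Et3N to give 17. Any F3 formed as a by-product of step 11 can be sent through this last operation as well.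

2. Step 8. What may go wrong: the ruthenium alkylidene may be trapped unproductively by the electron-rich 1,1-disubstituted enol-ether acrylate so that ring closure stalls, or the allyl vinyl ether may begin to undergo Claisen rearrangement on prolonged warming. The fallback builds the ring-A alkene by carbonyl olefination instead of metathesis; it sets out from 9 (and uses 5) and comes back at 11. Silylation of 9 (TBSCl, imidazole, DMF) would give tert-butyl(dimethyl){[(4R)-tetradec-1-en-4-yl]oxy}silane F5. Ozonolysis (O3, CH2Cl2, −78 °C; PPh3) would give (3R)-3-[(tert-butyldimethylsilyl)oxy]tridecanal F6. Horner–Wadsworth–Emmons reaction of F6 with the anion of 5 (LiN(SiMe3)2, THF, −78 °C to rt) would give ethyl (5R)-5-[(tert-butyldimethylsilyl)oxy]-2-{[(3R)-dec-1-en-3-yl]oxy}pentadec-2-enoate F7 as an E/Z mixture. HF·pyridine would free the hydroxy ester ethyl (5R)-2-{[(3R)-dec-1-en-3-yl]oxy}-5-hydroxypentadec-2-enoate F8. Catalytic camphorsulfonic acid in benzene at 50 °C, with PhSSPh/hν to equilibrate the alkene geometry through reversible thiyl-radical addition, would lactonize the isomer that has ester and chain cis and so funnel both isomers into 11.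

3. Step 9. What may go wrong: loss of chemoselectivity, either borane attack on the lactone carbonyl or opening of the enol-ether lactone during the peroxide work-up. The fallback replaces hydroboration/oxidation by a direct oxidation of the alkene; it sets out from 11 and comes back at 14, bypassing 13. An aldehyde-selective (anti-Markovnikov) Wacker oxidation of the allylic-ether vinyl group (PdCl2(PhCN)2, CuCl2·2H2O, AgNO2, tBuOH/MeNO2, O2, rt) would give 14 in one operation, with the proximal ether oxygen and the nitrite co-catalyst steering oxygen to the terminal carbon.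

Further compounds
F1 | step 11 | (3R)-3-{[(6R)-6-decyl-2-oxo-5,6-dihydro-2H-pyran-3-yl]oxy}decanoic acid | CCCCCCC[C@H](CC(=O)O)OC1=CC[C@@H](CCCCCCCCCC)OC1=O
F2 | step 11 | Se-phenyl (3R)-3-{[(6R)-6-decyl-2-oxo-5,6-dihydro-2H-pyran-3-yl]oxy}decaneselenoate | CCCCCCC[C@H](CC(=O)[Se]c1ccccc1)OC2=CC[C@@H](CCCCCCCCCC)OC2=O
F3 | step 11 | (2R,6R)-6-decyl-2-heptylhexahydropyrano[3,4-b]pyran-4,8-dione (epimer mixture at C4a and C8a) | CCCCCCCCCC[C@@H]1CC2C(O[C@H](CCCCCCC)CC2=O)C(=O)O1
F4 | step 11 | (2R,6R)-8a-bromo-6-decyl-2-heptylhexahydropyrano[3,4-b]pyran-4,8-dione (not isolated) | CCCCCCCCCC[C@@H]1CC2C(Br)(O[C@H](CCCCCCC)CC2=O)C(=O)O1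
F5 | step 8 | tert-butyl(dimethyl){[(4R)-tetradec-1-en-4-yl]oxy}silane | CCCCCCCCCC[C@H](CC=C)O[Si](C)(C)C(C)(C)C
F6 | step 8 | (3R)-3-[(tert-butyldimethylsilyl)oxy]tridecanal | CCCCCCCCCC[C@H](CC=O)O[Si](C)(C)C(C)(C)C
F7 | step 8 | ethyl (5R)-5-[(tert-butyldimethylsilyl)oxy]-2-{[(3R)-dec-1-en-3-yl]oxy}pentadec-2-enoate (E/Z mixture) | CCCCCCC[C@H](C=C)OC(=CC[C@@H](CCCCCCCCCC)O[Si](C)(C)C(C)(C)C)C(=O)OCC
F8 | step 8 | ethyl (5R)-2-{[(3R)-dec-1-en-3-yl]oxy}-5-hydroxypentadec-2-enoate (E/Z mixture) | CCCCCCC[C@H](C=C)OC(=CC[C@@H](CCCCCCCCCC)O)C(=O)OCC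
F0 | step 9 | none | none
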